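**Remarks on the chemistry.** The target is taken as the (1R,5R,6S) enantiomer encoded by the SMILES, with the tertiary hydroxyl cis to the epoxide oxygen. The core ring atoms are called C1 (ketone carbon), C2 (nitrogen-bearing carbon), C3 (=CH), C4 (carbinol carbon), C5 and C6 (epoxide carbons, C6 next to C1). The cyclopentane-1,3-dione amide end group is handled as its enol tautomer, as drawn in the target.

## Retrosynthetic overview

- Last disconnections: a Stille coupling at the C4 vinyl group (lower trienamide from a bromodienamide bearing the hydroxycyclopentenone ring) and a copper-catalysed C2–N amidation (upper cyclohexyl-dienamide), leaving a 2-bromo-epoxycyclohexenone.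
- Key disconnection: C2 is excised as a one-carbon unit. The six-membered 2-bromo enone comes from a cyclopentanone silyl enol ether by dibromocarbene (2+1) cycloaddition across C1=C3 (new bonds C1–C2 and C3–C2) and electrocyclic opening of the cyclopropane (the old C1–C3 bond is lost).
- Enabling feature: in the six-membered ring the carbonyl carbon C1 is flanked by the heteroatom-bearing sp2 carbon C2 and by C3–H, the array that a dihalocarbene ring expansion of a cyclic enol ether delivers. C4 is quaternary and C6 is an epoxide carbon, so the cyclopentanone can enolise only towards C3.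
- The cyclopentanone (C1, C3–C6) already carries all three stereocentres, set from (R)-4-silyloxycyclopentenone: epoxidation trans to the silyloxy group, acetylide addition anti to the epoxide, then oxidation of the silyloxy carbon to the C1 ketone.
- Ring order: epoxide on the purchased five-membered ring, then the transient cyclopropane, then the six-membered ring by expansion; the cyclohexyl and hydroxycyclopentenone rings are bought or made as fragments.

Key step: step 14

## Route

**Upper amide (steps 1–3)**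

Step 1
Reactants: 1 cyclohexanecarbaldehyde; 2 triethyl (E)-4-phosphonocrotonate
Product: 3 ethyl (2E,4E)-5-cyclohexylpenta-2,4-dienoate
Conditions: LiOH·H2O, 4 Å molecular sieves, THF, reflux
Reagents that add atoms: none
Why: Vinylogous Horner–Wadsworth–Emmons olefination; the stabilised phosphonate anion should give the E-alkene at the new C4=C5 bond and the 2E geometry of the crotonate is retained.

Step 2
Reactants: 3 ethyl (2E,4E)-5-cyclohexylpenta-2,4-dienoate
Product: 4 (2E,4E)-5-cyclohexylpenta-2,4-dienoic acid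
Conditions: LiOH, THF/MeOH/H2O, rt; then 1 M HCl
Reagents that add atoms: lithium hydroxide, [Li+].[OH-]
Why: Ester saponification; the conjugated dienoate is stable to aqueous hydroxide at room temperature and the alkene geometry is untouched.

Step 3
Reactants: 4 (2E,4E)-5-cyclohexylpenta-2,4-dienoic acid
Product: 6 (2E,4E)-5-cyclohexylpenta-2,4-dienamide, via dienoyl chloride 5 (not isolated)
Conditions: (COCl)2, DMF (cat.), CH2Cl2, 0 °C to rt; then aq. NH3, THF, 0 °C
Reagents that add atoms: ammonia, N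
Why: Acyl chloride formation followed by ammonolysis (acyl substitution) should give the primary amide without touching the diene.

**Lower bromodienamide (steps 4–8)**

Step 4
Reactants: 7 cyclopentane-1,3-dione
Product: 8 3-hydroxy-2-nitrocyclopent-2-en-1-one (2-nitrocyclopentane-1,3-dione, enol form)
Conditions: fuming HNO3, AcOH, 10 °C
Reagents that add atoms: nitric acid, O[N+](=O)[O-]
Why: Electrophilic nitration of the enol of a cyclic 1,3-dione occurs at the doubly activated C2.

Step 5
Reactants: 8 3-hydroxy-2-nitrocyclopent-2-en-1-one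
Product: 9 2-amino-3-hydroxycyclopent-2-en-1-one hydrochloride
Conditions: H2 (1 atm), Pd/C (10 wt % palladium on carbon), HCl, MeOH, rt
Reagents that add atoms: hydrogen chloride, Cl
Why: Catalytic hydrogenation of the nitro group to the amine, trapped as the hydrochloride so that the aminodione does not self-condense.

Step 6
Reactants: 10 glutaconaldehyde potassium salt (potassium (2E,4E)-5-oxopenta-1,3-dien-1-olate)
Product: 11 (2E,4E)-5-bromopenta-2,4-dienal
Conditions: PPh3, Br2, CH2Cl2, 0 °C; then 10, 0 °C to rt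
Reagents that add atoms: bromine, BrBr
Why: Deoxybromination of the dienolate oxygen by dibromotriphenylphosphorane (Appel-type) should give the thermodynamically favoured E,E-bromodienal.

Step 7
Reactants: 11 (2E,4E)-5-bromopenta-2,4-dienal
Product: 12 (2E,4E)-5-bromopenta-2,4-dienoic acid
Conditions: NaClO2, NaH2PO4, 2-methylbut-2-ene, t-BuOH/H2O, 0 °C to rt
Reagents that add atoms: sodium chlorite, [Na+].[O-]Cl=O
Why: Pinnick oxidation is selective for the aldehyde, and the alkene scavenger removes hypochlorous acid so the bromodiene is preserved.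

Step 8
Reactants: 12 (2E,4E)-5-bromopenta-2,4-dienoic acid; 9 2-amino-3-hydroxycyclopent-2-en-1-one hydrochloride
Product: 14 (2E,4E)-5-bromo-N-(2-hydroxy-5-oxocyclopent-1-en-1-yl)penta-2,4-dienamide, via bromodienoyl chloride 13 (not isolated)
Conditions: (COCl)2, DMF (cat.), CH2Cl2, 0 °C; then 9, Et3N, THF/CH2Cl2, −20 °C to rt
Reagents that add atoms: none
Why: N-acylation of the amine by the acid chloride (amide formation); the amine is more nucleophilic than the vinylogous-acid hydroxyl and any O-acyl isomer should transfer to nitrogen.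

**Core (steps 9–14)**

Step 9
Reactants: 15 (R)-4-[(tert-butyldimethylsilyl)oxy]cyclopent-2-en-1-one
Product: 16 (1S,4R,5R)-4-[(tert-butyldimethylsilyl)oxy]-6-oxabicyclo[3.1.0]hexan-2-one (epoxide trans to the silyloxy group)
Conditions: 30 % aq. H2O2, NaOH (0.2 equiv), MeOH, −20 °C
Reagents that add atoms: hydrogen peroxide, OO
Why: Weitz–Scheffer nucleophilic epoxidation; hydroperoxide adds to the enone face opposite the bulky 4-silyloxy group, which sets C5 and C6 with the epoxide trans to the silyl ether.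

Step 10
Reactants: 16 (1S,4R,5R)-4-[(tert-butyldimethylsilyl)oxy]-6-oxabicyclo[3.1.0]hexan-2-one; 17 ethynyltrimethylsilane
Product: 19 (1S,2S,4R,5R)-4-[(tert-butyldimethylsilyl)oxy]-2-[(trimethylsilyl)ethynyl]-6-oxabicyclo[3.1.0]hexan-2-ol (hydroxyl cis to the epoxide), via lithium silylacetylide 18 (not isolated)
Conditions: 17, n-BuLi, THF, −78 °C; then 16, −78 °C; aq. NH4Cl
Reagents that add atoms: none
Why: 1,2-Addition of a lithium acetylide to the ketone; attack on the convex face anti to the adjacent epoxide oxygen should set C4 with the new hydroxyl cis to the epoxide.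

Step 11
Reactants: 19 (1S,2S,4R,5R)-4-[(tert-butyldimethylsilyl)oxy]-2-[(trimethylsilyl)ethynyl]-6-oxabicyclo[3.1.0]hexan-2-ol
Product: 20 (1S,2S,4R,5S)-2-[(trimethylsilyl)ethynyl]-6-oxabicyclo[3.1.0]hexane-2,4-diol
Conditions: HF·pyridine, pyridine, THF, 0 °C to rt
Reagents that add atoms: none
Why: Buffered acidic fluoride cleaves the secondary silyl ether, should spare the C-silyl alkyne and the epoxide, and avoids the base that could trigger Payne rearrangement of the trans-epoxy alcohol.

Step 12
Reactants: 20 (1S,2S,4R,5S)-2-[(trimethylsilyl)ethynyl]-6-oxabicyclo[3.1.0]hexane-2,4-diol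
Product: 21 (1R,4S,5S)-4-hydroxy-4-[(trimethylsilyl)ethynyl]-6-oxabicyclo[3.1.0]hexan-2-one
Conditions: Dess–Martin periodinane, pyridine, CH2Cl2, 0 °C to rt
Reagents that add atoms: none
Why: Dess–Martin oxidation of the only secondary alcohol under near-neutral conditions gives the C1 ketone and erases the relay stereocentre; the tertiary alcohol cannot be oxidised.

Step 13
Reactants: 21 (1R,4S,5S)-4-hydroxy-4-[(trimethylsilyl)ethynyl]-6-oxabicyclo[3.1.0]hexan-2-one
Product: 22 (1R,4S,5S)-2,4-bis[(trimethylsilyl)oxy]-4-[(trimethylsilyl)ethynyl]-6-oxabicyclo[3.1.0]hex-2-ene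
Conditions: TMSOTf (2.5 equiv), Et3N (5 equiv), CH2Cl2, −78 °C; non-aqueous work-up, used crude
Reagents that add atoms: trimethylsilyl trifluoromethanesulfonate, C[Si](C)(C)OS(=O)(=O)C(F)(F)F
Why: Soft enolisation and silylation; only C3 carries enolisable hydrogen, the tertiary hydroxyl is silylated in the same operation, and excess amine keeps the triflate from ionising the epoxide.

Step 14
Reactants: 22 (1R,4S,5S)-2,4-bis[(trimethylsilyl)oxy]-4-[(trimethylsilyl)ethynyl]-6-oxabicyclo[3.1.0]hex-2-ene; 23 bromoform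
Product: 26 (1R,5S,6S)-3-bromo-5-[(trimethylsilyl)ethynyl]-5-[(trimethylsilyl)oxy]-7-oxabicyclo[4.1.0]hept-3-en-2-one, via dibromocarbene 24 (not isolated), via gem-dibromocyclopropane 25 (not isolated)
Conditions: KOtBu (2.2 equiv), pentane, −30 °C to rt
Reagents that add atoms: none
Why: KOtBu converts bromoform into dibromocarbene 24, which adds in a concerted cheletropic (2+1) cycloaddition to the electron-rich enol ether C1=C3 of 22, forming the C1–C2 and C3–C2 bonds at once and so closing the cyclopropane and the six-membered periphery C1–C2–C3–C4–C5–C6 of 25. The strained 1-siloxy-gem-dibromocyclopropane then loses the bromide syn to the five-membered ring in a disrotatory cyclopropyl-to-allyl electrocyclic opening assisted by the siloxy oxygen, which cleaves the former C1–C3 bond, and loss of the silyl group from the oxocarbenium ion leaves the 2-bromo enone 26; the closest known reaction type is the dihalocarbene one-carbon ring expansion of cyclic silyl enol ethers to 2-halocycloalk-2-enones. No stereocentre of the product is created: C4, C5 and C6 are carried over unchanged, and the two cyclopropane stereocentres of 25 (carbene expected anti to the epoxide) vanish on opening, so facial selectivity does not matter. The step needs chemoselectivity for the enol ether over the silylalkyne and a single regiochemistry of opening; the first is secured by the much higher nucleophilicity of the silyl enol ether towards the electrophilic carbene, the second by the siloxy group on C1, which fixes the carbonyl at C1 and the bromo-alkene at C2=C3. Excess KOtBu traps the released silyl bromide as tert-butoxytrimethylsilane, so no Lewis acid is left to open the epoxide or ionise unreacted epoxy enol silane.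

**Union and end game (steps 15–18)**

Step 15
Reactants: 26 (1R,5S,6S)-3-bromo-5-[(trimethylsilyl)ethynyl]-5-[(trimethylsilyl)oxy]-7-oxabicyclo[4.1.0]hept-3-en-2-one; 6 (2E,4E)-5-cyclohexylpenta-2,4-dienamide
Product: 27 (2E,4E)-5-cyclohexyl-N-[(1R,5S,6S)-2-oxo-5-[(trimethylsilyl)ethynyl]-5-[(trimethylsilyl)oxy]-7-oxabicyclo[4.1.0]hept-3-en-3-yl]penta-2,4-dienamide
Conditions: CuI (10 mol %), N,N'-dimethylethylenediamine (20 mol %), K2CO3, toluene, 70 °C
Reagents that add atoms: none
Why: Copper-catalysed Goldberg–Buchwald amidation of the vinyl bromide of the 2-bromo enone with the primary amide should install the C2–N bond with retention at the sp2 carbon under anhydrous, weakly basic conditions that both silyl groups and the epoxide tolerate.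

Step 16
Reactants: 27 (2E,4E)-5-cyclohexyl-N-[(1R,5S,6S)-2-oxo-5-[(trimethylsilyl)ethynyl]-5-[(trimethylsilyl)oxy]-7-oxabicyclo[4.1.0]hept-3-en-3-yl]penta-2,4-dienamide
Product: 28 (2E,4E)-5-cyclohexyl-N-[(1R,5S,6S)-5-ethynyl-5-hydroxy-2-oxo-7-oxabicyclo[4.1.0]hept-3-en-3-yl]penta-2,4-dienamide
Conditions: TBAF (2.2 equiv), AcOH (2.2 equiv), THF, 0 °C
Reagents that add atoms: none
Why: Buffered fluoride cleaves the alkynyl C–Si and the tertiary O–Si bonds; the syn hydroxy epoxide cannot undergo Payne rearrangement because the hydroxyl is on the same face as the epoxide oxygen.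

Step 17
Reactants: 28 (2E,4E)-5-cyclohexyl-N-[(1R,5S,6S)-5-ethynyl-5-hydroxy-2-oxo-7-oxabicyclo[4.1.0]hept-3-en-3-yl]penta-2,4-dienamide
Product: 29 (2E,4E)-5-cyclohexyl-N-[(1R,5S,6S)-5-hydroxy-2-oxo-5-[(E)-2-(tributylstannyl)ethenyl]-7-oxabicyclo[4.1.0]hept-3-en-3-yl]penta-2,4-dienamide
Conditions: Bu3SnH (1.2 equiv), PdCl2(PPh3)2 (3 mol %), THF, 0 °C
Reagents that add atoms: tributyltin hydride, CCCC[SnH](CCCC)CCCC
Why: Palladium-catalysed syn-hydrostannation of the terminal alkyne; the fully substituted propargylic carbon should direct tin to the terminus and give the E-vinylstannane faster than the hindered enone is reduced.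

Step 18
Reactants: 29 (2E,4E)-5-cyclohexyl-N-[(1R,5S,6S)-5-hydroxy-2-oxo-5-[(E)-2-(tributylstannyl)ethenyl]-7-oxabicyclo[4.1.0]hept-3-en-3-yl]penta-2,4-dienamide; 14 (2E,4E)-5-bromo-N-(2-hydroxy-5-oxocyclopent-1-en-1-yl)penta-2,4-dienamide
Product: 30 (2E,4E)-5-cyclohexyl-N-[(1R,5R,6S)-5-hydroxy-5-[(1E,3E,5E)-7-[(2-hydroxy-5-oxocyclopent-1-en-1-yl)amino]-7-oxohepta-1,3,5-trien-1-yl]-2-oxo-7-oxabicyclo[4.1.0]hept-3-en-3-yl]penta-2,4-dienamide (target)
Conditions: Pd2(dba)3 (5 mol %), AsPh3 (20 mol %), DMF, rt, dark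
Reagents that add atoms: none
Why: Stille cross-coupling of the vinylstannane with the vinyl bromide proceeds with retention of both alkene geometries under neutral conditions and should give the E,E,E-triene without protecting groups.

## Compound list

1 | cyclohexanecarbaldehyde | O=CC1CCCCC1 | starting material
2 | triethyl (E)-4-phosphonocrotonate | CCOC(=O)/C=C/CP(=O)(OCC)OCC | starting material
3 | ethyl (2E,4E)-5-cyclohexylpenta-2,4-dienoate | CCOC(=O)/C=C/C=C/C1CCCCC1 | intermediate
4 | (2E,4E)-5-cyclohexylpenta-2,4-dienoic acid | OC(=O)/C=C/C=C/C1CCCCC1 | intermediate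
5 | (2E,4E)-5-cyclohexylpenta-2,4-dienoyl chloride | ClC(=O)/C=C/C=C/C1CCCCC1 | intermediate (not isolated)
6 | (2E,4E)-5-cyclohexylpenta-2,4-dienamide | NC(=O)/C=C/C=C/C1CCCCC1 | intermediate
7 | cyclopentane-1,3-dione | O=C1CCC(=O)C1 | starting material
8 | 3-hydroxy-2-nitrocyclopent-2-en-1-one | O=C1CCC(O)=C1[N+](=O)[O-] | intermediate
9 | 2-amino-3-hydroxycyclopent-2-en-1-one hydrochloride | Cl.NC1=C(O)CCC1=O | intermediate
10 | glutaconaldehyde potassium salt | [K+].[O-]/C=C/C=C/C=O | starting material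
11 | (2E,4E)-5-bromopenta-2,4-dienal | O=C/C=C/C=C/Br | intermediate
12 | (2E,4E)-5-bromopenta-2,4-dienoic acid | OC(=O)/C=C/C=C/Br | intermediate
13 | (2E,4E)-5-bromopenta-2,4-dienoyl chloride | ClC(=O)/C=C/C=C/Br | intermediate (not isolated)
14 | (2E,4E)-5-bromo-N-(2-hydroxy-5-oxocyclopent-1-en-1-yl)penta-2,4-dienamide | O=C(/C=C/C=C/Br)NC1=C(O)CCC1=O | intermediate
15 | (R)-4-[(tert-butyldimethylsilyl)oxy]cyclopent-2-en-1-one | O=C1C=C[C@H](O[Si](C)(C)C(C)(C)C)C1 | starting material
16 | (1S,4R,5R)-4-[(tert-butyldimethylsilyl)oxy]-6-oxabicyclo[3.1.0]hexan-2-one | C1C(=O)[C@H]2O[C@H]2[C@@H]1O[Si](C)(C)C(C)(C)C | intermediate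
17 | ethynyltrimethylsilane | C#C[Si](C)(C)C | starting material
18 | lithium (trimethylsilyl)acetylide | [Li]C#C[Si](C)(C)C | intermediate (not isolated)
19 | (1S,2S,4R,5R)-4-[(tert-butyldimethylsilyl)oxy]-2-[(trimethylsilyl)ethynyl]-6-oxabicyclo[3.1.0]hexan-2-ol | C1[C@](O)(C#C[Si](C)(C)C)[C@H]2O[C@H]2[C@@H]1O[Si](C)(C)C(C)(C)C | intermediate
20 | (1S,2S,4R,5S)-2-[(trimethylsilyl)ethynyl]-6-oxabicyclo[3.1.0]hexane-2,4-diol | C1[C@](O)(C#C[Si](C)(C)C)[C@H]2O[C@H]2[C@@H]1O | intermediate
21 | (1R,4S,5S)-4-hydroxy-4-[(trimethylsilyl)ethynyl]-6-oxabicyclo[3.1.0]hexan-2-one | C1[C@](O)(C#C[Si](C)(C)C)[C@H]2O[C@H]2C1=O | intermediate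
22 | (1R,4S,5S)-2,4-bis[(trimethylsilyl)oxy]-4-[(trimethylsilyl)ethynyl]-6-oxabicyclo[3.1.0]hex-2-ene | C[Si](C)(C)OC1=C[C@](O[Si](C)(C)C)(C#C[Si](C)(C)C)[C@H]2O[C@@H]12 | intermediate
23 | bromoform | BrC(Br)Br | starting material
24 | dibromocarbene | Br[C]Br | intermediate (not isolated)
25 | 7,7-dibromo-1,5-bis[(trimethylsilyl)oxy]-5-[(trimethylsilyl)ethynyl]-3-oxatricyclo[4.1.0.0(2,4)]heptane, cyclopropane anti to the epoxide | BrC1(Br)[C@@H]2[C@](O[Si](C)(C)C)(C#C[Si](C)(C)C)[C@H]3O[C@H]3[C@]12O[Si](C)(C)C | intermediate (not isolated)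
26 | (1R,5S,6S)-3-bromo-5-[(trimethylsilyl)ethynyl]-5-[(trimethylsilyl)oxy]-7-oxabicyclo[4.1.0]hept-3-en-2-one | BrC1=C[C@](O[Si](C)(C)C)(C#C[Si](C)(C)C)[C@H]2O[C@H]2C1=O | intermediate
27 | (2E,4E)-5-cyclohexyl-N-[(1R,5S,6S)-2-oxo-5-[(trimethylsilyl)ethynyl]-5-[(trimethylsilyl)oxy]-7-oxabicyclo[4.1.0]hept-3-en-3-yl]penta-2,4-dienamide | O=C(/C=C/C=C/C1CCCCC1)NC1=C[C@](O[Si](C)(C)C)(C#C[Si](C)(C)C)[C@H]2O[C@H]2C1=O | intermediate
28 | (2E,4E)-5-cyclohexyl-N-[(1R,5S,6S)-5-ethynyl-5-hydroxy-2-oxo-7-oxabicyclo[4.1.0]hept-3-en-3-yl]penta-2,4-dienamide | O=C(/C=C/C=C/C1CCCCC1)NC1=C[C@](O)(C#C)[C@H]2O[C@H]2C1=O | intermediate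
29 | (2E,4E)-5-cyclohexyl-N-[(1R,5S,6S)-5-hydroxy-2-oxo-5-[(E)-2-(tributylstannyl)ethenyl]-7-oxabicyclo[4.1.0]hept-3-en-3-yl]penta-2,4-dienamide | O=C(/C=C/C=C/C1CCCCC1)NC1=C[C@](O)(/C=C/[Sn](CCCC)(CCCC)CCCC)[C@H]2O[C@H]2C1=O | intermediate
30 | (2E,4E)-5-cyclohexyl-N-[(1R,5R,6S)-5-hydroxy-5-[(1E,3E,5E)-7-[(2-hydroxy-5-oxocyclopent-1-en-1-yl)amino]-7-oxohepta-1,3,5-trien-1-yl]-2-oxo-7-oxabicyclo[4.1.0]hept-3-en-3-yl]penta-2,4-dienamide | O=C(/C=C/C=C/C1CCCCC1)NC1=C[C@](O)(/C=C/C=C/C=C/C(=O)NC2=C(O)CCC2=O)[C@H]2O[C@H]2C1=O | target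

## Step count and risks

Total step count: 18. Longest linear sequence: 10 steps (15 to 30, steps 9–18).

Steps most likely to fail:

1. **Step 14.** What may go wrong: the alkoxide may desilylate the enol ether before the carbene is captured, or the epoxide may be opened by bromide during the cyclopropane opening. Fallback (sets out from 22, comes back at 27): Furukawa–Simmons–Smith cyclopropanation of 22 (Et2Zn, CH2I2, CH2Cl2, 0 °C) would give the siloxycyclopropane 1,5-bis[(trimethylsilyl)oxy]-5-[(trimethylsilyl)ethynyl]-3-oxatricyclo[4.1.0.0(2,4)]heptane F1. Ito–Saegusa oxidative ring expansion (FeCl3, DMF, 0 °C) would cleave the internal cyclopropane bond to the 4-chloro-5-[(trimethylsilyl)ethynyl]-5-[(trimethylsilyl)oxy]-7-oxabicyclo[4.1.0]heptan-2-one F2 (chlorine-bearing carbon as an epimer mixture). NaOAc in MeOH would eliminate hydrogen chloride to the enone (1R,5S,6S)-5-[(trimethylsilyl)ethynyl]-5-[(trimethylsilyl)oxy]-7-oxabicyclo[4.1.0]hept-3-en-2-one F3. Iodine and pyridine (α-iodination of the enone) would give the (1R,5S,6S)-3-iodo-5-[(trimethylsilyl)ethynyl]-5-[(trimethylsilyl)oxy]-7-oxabicyclo[4.1.0]hept-3-en-2-one F4, and its copper-catalysed amidation with 6 under the conditions of step 15 leads to 27.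

2. **Step 15.** What may go wrong: sluggish C–N coupling of the weakly nucleophilic conjugated primary amide at the hindered 2-bromo enone, with base-induced degradation of the epoxy enone taking over. Fallback (sets out from 26, comes back at 27): coupling of 26 with the more reactive tert-butyl carbamate (Pd2(dba)3, Xantphos, Cs2CO3, dioxane, 80 °C) would give tert-butyl N-[(1R,5S,6S)-2-oxo-5-[(trimethylsilyl)ethynyl]-5-[(trimethylsilyl)oxy]-7-oxabicyclo[4.1.0]hept-3-en-3-yl]carbamate F5. Deprotonation with LiN(SiMe3)2 at −78 °C and acylation with the acid chloride 5 (made from 4 as in step 3) would give the N-Boc-N-dienoyl imide F6. Mg(ClO4)2 in MeCN would then remove the carbamate selectively to give 27, so the amide bond is made by acylation instead of by coupling the intact dienamide.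

3. **Step 17.** What may go wrong: competing palladium hydride conjugate reduction of the enone, formation of the internal stannane regioisomer, or protodestannylation on purification. Fallback (sets out from 28, comes back at 30, replacing steps 17 and 18): Sonogashira coupling of 28 with 14 (PdCl2(PPh3)2, CuI, Et3N, THF, rt) would give the dienyne (2E,4E)-7-[(1R,5S,6S)-3-[(2E,4E)-5-cyclohexylpenta-2,4-dienamido]-5-hydroxy-4-oxo... core]-N-(2-hydroxy-5-oxocyclopent-1-en-1-yl)hepta-2,4-dien-6-ynamide F7 (the target with the C4-bound alkene as an alkyne). Ruthenium-catalysed trans-hydrosilylation ([Cp*Ru(MeCN)3]PF6, (EtO)3SiH, CH2Cl2, 0 °C to rt) would give the triethoxysilyl triene F8 (silicon on the alkene carbon remote from C4, hydrogen and silicon added anti; the regiochemistry is immaterial). Protodesilylation with AgF in THF/MeOH/H2O would then give the E-alkene of 30.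

Further compounds
F1 | step 14 | 1,5-bis[(trimethylsilyl)oxy]-5-[(trimethylsilyl)ethynyl]-3-oxatricyclo[4.1.0.0(2,4)]heptane, cyclopropane anti to the epoxide | C1[C@@H]2[C@](O[Si](C)(C)C)(C#C[Si](C)(C)C)[C@H]3O[C@H]3[C@]12O[Si](C)(C)C
F2 | step 14 | 4-chloro-5-[(trimethylsilyl)ethynyl]-5-[(trimethylsilyl)oxy]-7-oxabicyclo[4.1.0]heptan-2-one, chlorine-bearing carbon as epimer mixture | ClC1[C@](O[Si](C)(C)C)(C#C[Si](C)(C)C)[C@H]2O[C@H]2C(=O)C1
F3 | step 14 | (1R,5S,6S)-5-[(trimethylsilyl)ethynyl]-5-[(trimethylsilyl)oxy]-7-oxabicyclo[4.1.0]hept-3-en-2-one | C1=C[C@](O[Si](C)(C)C)(C#C[Si](C)(C)C)[C@H]2O[C@H]2C1=O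
F4 | step 14 | (1R,5S,6S)-3-iodo-5-[(trimethylsilyl)ethynyl]-5-[(trimethylsilyl)oxy]-7-oxabicyclo[4.1.0]hept-3-en-2-one | IC1=C[C@](O[Si](C)(C)C)(C#C[Si](C)(C)C)[C@H]2O[C@H]2C1=O
F5 | step 15 | tert-butyl N-[(1R,5S,6S)-2-oxo-5-[(trimethylsilyl)ethynyl]-5-[(trimethylsilyl)oxy]-7-oxabicyclo[4.1.0]hept-3-en-3-yl]carbamate | CC(C)(C)OC(=O)NC1=C[C@](O[Si](C)(C)C)(C#C[Si](C)(C)C)[C@H]2O[C@H]2C1=O
F6 | step 15 | tert-butyl N-[(2E,4E)-5-cyclohexylpenta-2,4-dienoyl]-N-[(1R,5S,6S)-2-oxo-5-[(trimethylsilyl)ethynyl]-5-[(trimethylsilyl)oxy]-7-oxabicyclo[4.1.0]hept-3-en-3-yl]carbamate | O=C(/C=C/C=C/C1CCCCC1)N(C(=O)OC(C)(C)C)C1=C[C@](O[Si](C)(C)C)(C#C[Si](C)(C)C)[C@H]2O[C@H]2C1=O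
F7 | step 17 | dienyne analogue of the target, (2E,4E)-hepta-2,4-dien-6-ynamide chain on C4 | O=C(/C=C/C=C/C1CCCCC1)NC1=C[C@](O)(C#C/C=C/C=C/C(=O)NC2=C(O)CCC2=O)[C@H]2O[C@H]2C1=O
F8 | step 17 | 6-(triethoxysilyl) derivative of the target triene, silicon cis to C4 | O=C(/C=C/C=C/C1CCCCC1)NC1=C[C@](O)(/C=C(/C=C/C=C/C(=O)NC2=C(O)CCC2=O)[Si](OCC)(OCC)OCC)[C@H]2O[C@H]2C1=O
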